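**Strategy.** The route rests on disconnecting the enol-lactone bond O1–C5 of the furanone ring. The exocyclic C5=C6 alkene is E (C4 and C7 cis, O1 trans to C7), a geometry that anti-oxymetalation of an alkyne cannot deliver. The ring is therefore closed by a copper-catalysed intramolecular O-vinylation of a carboxylic acid with an (E)-alkenyl bromide, which forms O1–C5 with retention and so writes the bromide geometry into the ylidene lactone. The precursor is an acyclic 4-bromo-3-hydroxy-2-methylalk-4-enoic acid, made by a bromo-Horner–Wadsworth–Emmons olefination and a propionate aldol. A final double oxidation reveals the tetronic acid and the furyl ketone.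

Key step: step 13

Remark: locants follow the target (O1, lactone carbonyl C2, methyl-bearing C3, enol carbon C4, C5, exocyclic C6, stereocentre C7, chain C8 to C17, ketone carbon C18). C18 (before step 14) and C3/C4 (between steps 12 and 14) all end sp2, so they are carried as stereoisomeric mixtures and their SMILES carry no stereo label.

Step 1
Reactants: 1 hept-6-ynoic acid; 2 (S)-4-benzyloxazolidin-2-one
Product: 4 (S)-4-benzyl-3-(hept-6-ynoyl)oxazolidin-2-one, via mixed pivalic anhydride 3 (not isolated)
Conditions: PivCl, Et3N, THF, -20 °C; then 2, LiCl, -20 °C to rt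
Reagents that add atoms: none
Why: N-acylation of the LiCl-activated oxazolidinone by the mixed anhydride at its less hindered carbonyl installs the chiral auxiliary that will control C7.

Step 2
Reactants: 4 (S)-4-benzyl-3-(hept-6-ynoyl)oxazolidin-2-one
Product: 6 (S)-4-benzyl-3-[(2S)-2-methylhept-6-ynoyl]oxazolidin-2-one, via sodium enolate 5 (not isolated)
Conditions: NaN(SiMe3)2, THF, -78 °C; then MeI, -78 °C
Reagents that add atoms: iodomethane CI
Why: Auxiliary-controlled (Evans) enolate alkylation, in which the chelated (Z)-enolate is methylated on the face opposite the benzyl group and so sets C7 as (S), the imide α-CH2 being far more acidic than the alkyne C–H.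

Step 3
Reactants: 6 (S)-4-benzyl-3-[(2S)-2-methylhept-6-ynoyl]oxazolidin-2-one
Product: 7 (2S)-2-methylhept-6-yn-1-ol
Conditions: LiBH4, MeOH (1 equiv), Et2O, 0 °C
Reagents that add atoms: none
Why: Reductive cleavage of the imide by borohydride should release the primary alcohol without touching the alkyne or the α-stereocentre and return the auxiliary.

Step 4
Reactants: 8 geranyl acetate
Product: 10 (2E)-3-methyl-6-oxohex-2-en-1-yl acetate, via ozonide 9 (not isolated)
Conditions: O3 (about 1 equiv), CH2Cl2, -78 °C; then PPh3, -78 °C to rt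
Reagents that add atoms: ozone [O-][O+]=O
Why: Ozonolysis should be chemoselective for the electron-rich 6,7-alkene because the 2,3-alkene is deactivated by the allylic acetoxy group, leaving the (E)-alkene that becomes C14=C15 intact.

Step 5
Reactants: 11 3-bromofuran; 10 (2E)-3-methyl-6-oxohex-2-en-1-yl acetate
Product: 14 (4E)-6-acetoxy-1-(furan-3-yl)-4-methylhex-4-en-1-yl pivalate, via 3-furyllithium 12 (not isolated), via lithium alkoxide 13 (not isolated)
Conditions: n-BuLi, THF, -78 °C; then 10, -78 °C; then PivCl, -78 to 0 °C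
Reagents that add atoms: pivaloyl chloride CC(C)(C)C(Cl)=O
Why: Bromine–lithium exchange and 1,2-addition of the aryllithium to the aldehyde (much faster than attack on the acetate at -78 °C) followed by in situ O-acylation gives the protected racemic C18 carbinol.

Step 6
Reactants: 7 (2S)-2-methylhept-6-yn-1-ol; 14 (4E)-6-acetoxy-1-(furan-3-yl)-4-methylhex-4-en-1-yl pivalate
Product: 16 (2S,6E,9E)-13-(furan-3-yl)-1-hydroxy-2,6,10-trimethyltrideca-6,9-dien-13-yl pivalate, via alkenylalane 15 (not isolated)
Conditions: AlMe3 (3 equiv), Cp2ZrCl2 (cat.), CH2Cl2, 0 °C to rt; then THF, 14, Pd(PPh3)4 (5 mol %), rt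
Reagents that add atoms: trimethylaluminium C[Al](C)C
Why: Zirconium-catalysed syn-methylalumination of the terminal alkyne (Negishi carboalumination) sets the (E)-C11=C12 alkene, and palladium-catalysed coupling of the alkenylalane at the primary terminus of the allylic acetate with retention of both geometries gives the skipped diene.

Step 7
Reactants: 16 (2S,6E,9E)-13-(furan-3-yl)-1-hydroxy-2,6,10-trimethyltrideca-6,9-dien-13-yl pivalate
Product: 17 (2S,6E,9E)-13-(furan-3-yl)-2,6,10-trimethyl-1-oxotrideca-6,9-dien-13-yl pivalate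
Conditions: Dess–Martin periodinane, pyridine, CH2Cl2, 0 °C
Reagents that add atoms: none
Why: Buffered Dess–Martin oxidation of the primary alcohol should give the α-branched aldehyde without epimerisation at C7, the crude aldehyde being used at once.

Step 8
Reactants: 18 methyl 2-[bis(2,2,2-trifluoroethoxy)phosphoryl]acetate
Product: 20 methyl 2-bromo-2-[bis(2,2,2-trifluoroethoxy)phosphoryl]acetate, via dibromophosphonate 19 (not isolated)
Conditions: Br2, NaOH, H2O, 0 °C; then Na2SO3, H2O, 0 °C
Reagents that add atoms: bromine BrBr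
Why: Exhaustive hypobromite bromination of the activated methylene followed by reductive mono-debromination with sulfite should give the monobromophosphonate free of unbrominated reagent.

Step 9
Reactants: 20 methyl 2-bromo-2-[bis(2,2,2-trifluoroethoxy)phosphoryl]acetate; 17 (2S,6E,9E)-13-(furan-3-yl)-2,6,10-trimethyl-1-oxotrideca-6,9-dien-13-yl pivalate
Product: 22 methyl (2E,4S,8E,11E)-2-bromo-15-(furan-3-yl)-4,8,12-trimethyl-15-(pivaloyloxy)pentadeca-2,8,11-trienoate, via potassium phosphonate anion 21 (not isolated)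
Conditions: t-BuOK, 18-crown-6, THF, -78 °C; then 17, -78 °C
Reagents that add atoms: none
Why: Horner–Wadsworth–Emmons olefination with a bis(trifluoroethyl) phosphonate (Still–Gennari-type kinetic control) places the ester cis to C7 and therefore Br trans to C7, giving the (2E)-bromoacrylate, while -78 °C should prevent epimerisation at C7.

Step 10
Reactants: 22 methyl (2E,4S,8E,11E)-2-bromo-15-(furan-3-yl)-4,8,12-trimethyl-15-(pivaloyloxy)pentadeca-2,8,11-trienoate
Product: 23 (2E,4S,8E,11E)-2-bromo-15-(furan-3-yl)-4,8,12-trimethylpentadeca-2,8,11-triene-1,15-diol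
Conditions: i-Bu2AlH (excess), CH2Cl2, -78 to 0 °C
Reagents that add atoms: none
Why: Hydride reduction converts the ester 1,2 into the allylic alcohol and cleaves the pivalate in the same operation, leaving the alkenyl bromide and all alkene geometries untouched.

Step 11
Reactants: 23 (2E,4S,8E,11E)-2-bromo-15-(furan-3-yl)-4,8,12-trimethylpentadeca-2,8,11-triene-1,15-diol
Product: 24 (2E,4S,8E,11E)-2-bromo-15-(furan-3-yl)-15-hydroxy-4,8,12-trimethylpentadeca-2,8,11-trienal
Conditions: TEMPO (10 mol %), PhI(OAc)2, CH2Cl2, pH 7 buffer, 0 °C, dark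
Reagents that add atoms: none
Why: Oxoammonium oxidation is selective for the primary allylic alcohol over the secondary C18 carbinol and does not isomerise cis-substituted enals (any C18 ketone formed converges in step 14).

Step 12
Reactants: 25 propionic acid; 24 (2E,4S,8E,11E)-2-bromo-15-(furan-3-yl)-15-hydroxy-4,8,12-trimethylpentadeca-2,8,11-trienal
Product: 27 (4E,6S,10E,13E)-4-bromo-17-(furan-3-yl)-3,17-dihydroxy-2,6,10,14-tetramethylheptadeca-4,10,13-trienoic acid, via dilithium propionate dianion 26 (not isolated)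
Conditions: LiN(i-Pr)2 (2 equiv per acid), THF, 0 °C; then 24, -78 °C; aq. HCl to pH 3
Reagents that add atoms: none
Why: Aldol addition of the carboxylic acid dianion to the aldehyde carbonyl at -78 °C gives the β-hydroxy acid directly, the two new centres (C3, C4) being formed unselectively because both are erased in step 14.

Step 13
Reactants: 27 (4E,6S,10E,13E)-4-bromo-17-(furan-3-yl)-3,17-dihydroxy-2,6,10,14-tetramethylheptadeca-4,10,13-trienoic acid
Product: 28 (5E)-5-[(2S,6E,9E)-13-(furan-3-yl)-13-hydroxy-2,6,10-trimethyltrideca-6,9-dien-1-ylidene]-4-hydroxy-3-methyldihydrofuran-2(3H)-one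
Conditions: CuI (20 mol %), trans-N,N'-dimethylcyclohexane-1,2-diamine (40 mol %), K2CO3, THF, 65 °C, degassed, dark
Reagents that add atoms: none
Why: The potassium carboxylate binds diamine-ligated monovalent copper, the C5–Br bond is activated within this complex (oxidative addition to an alkenyl trivalent copper carboxylate or a four-centre metathesis) and C–O reductive elimination forms O1–C5. The closest known reaction type is the copper-catalysed Ullmann-type intramolecular O-vinylation of carboxylic acids with vinyl bromides to enol lactones. The furanone ring closes in the 5-exo mode on the sp2 carbon C5, the C5=C6 bond remaining exocyclic. No stereocentre is created; the C5=C6 geometry is transferred with retention from the (E)-bromide, so C4 stays cis to C7 and O1 ends trans to C7, and C7 itself is not touched. The step needs O-selectivity for the carboxylate and freedom from elimination: the C4–OH could only close a three-membered ring, the C18–OH would have to react intermolecularly, and H6 is cis to Br so that anti-dehydrobromination to an alkyne is not available.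

Step 14
Reactants: 28 (5E)-5-[(2S,6E,9E)-13-(furan-3-yl)-13-hydroxy-2,6,10-trimethyltrideca-6,9-dien-1-ylidene]-4-hydroxy-3-methyldihydrofuran-2(3H)-one
Product: 29 (5E)-5-[(2S,6E,9E)-13-(furan-3-yl)-2,6,10-trimethyl-13-oxotrideca-6,9-dien-1-ylidene]-4-hydroxy-3-methylfuran-2(5H)-one (target, CNP0018619.1)
Conditions: Dess–Martin periodinane (3 equiv), pyridine, CH2Cl2, 0 °C, dark; pH 3 work-up
Reagents that add atoms: none
Why: Dess–Martin oxidation of both secondary carbinols turns C18–OH into the 3-furyl ketone and C4–OH into the furan-2,4-dione that enolises to the tetronic acid (C3=C4–OH), and buffering, darkness and a short reaction time should preserve the (E)-C5=C6 geometry and C7.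

**Compound list**

1 | hept-6-ynoic acid | OC(=O)CCCCC#C | starting material
2 | (S)-4-benzyloxazolidin-2-one | O=C1N[C@@H](Cc2ccccc2)CO1 | starting material
3 | hept-6-ynoic pivalic anhydride (not isolated) | C#CCCCCC(=O)OC(=O)C(C)(C)C | intermediate
4 | (S)-4-benzyl-3-(hept-6-ynoyl)oxazolidin-2-one | C#CCCCCC(=O)N1[C@@H](Cc2ccccc2)COC1=O | intermediate
5 | sodium (Z)-enolate of 4 (not isolated) | [Na+].[O-]/C(=C\CCCC#C)N1[C@@H](Cc2ccccc2)COC1=O | intermediate
6 | (S)-4-benzyl-3-[(2S)-2-methylhept-6-ynoyl]oxazolidin-2-one | C#CCCC[C@H](C)C(=O)N1[C@@H](Cc2ccccc2)COC1=O | intermediate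
7 | (2S)-2-methylhept-6-yn-1-ol | C#CCCC[C@H](C)CO | intermediate
8 | geranyl acetate, (2E)-3,7-dimethylocta-2,6-dien-1-yl acetate | CC(=O)OC/C=C(\C)CCC=C(C)C | starting material
9 | ozonide of the 6,7-alkene of 8 (not isolated) | CC(=O)OC/C=C(\C)CCC1OOC(C)(C)O1 | intermediate
10 | (2E)-3-methyl-6-oxohex-2-en-1-yl acetate | CC(=O)OC/C=C(\C)CCC=O | intermediate
11 | 3-bromofuran | Brc1ccoc1 | starting material
12 | 3-furyllithium (not isolated) | [Li]c1ccoc1 | intermediate
13 | lithium (4E)-6-acetoxy-1-(furan-3-yl)-4-methylhex-4-en-1-olate (not isolated) | CC(=O)OC/C=C(\C)CCC([O-])c1ccoc1.[Li+] | intermediate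
14 | (4E)-6-acetoxy-1-(furan-3-yl)-4-methylhex-4-en-1-yl pivalate | CC(=O)OC/C=C(\C)CCC(OC(=O)C(C)(C)C)c1ccoc1 | intermediate
15 | (E)-alkenylalane from methylalumination of 7, O-dimethylaluminium alkoxide (not isolated) | C[Al](C)/C=C(\C)CCC[C@H](C)CO[Al](C)C | intermediate
16 | (2S,6E,9E)-13-(furan-3-yl)-1-hydroxy-2,6,10-trimethyltrideca-6,9-dien-13-yl pivalate | OC[C@@H](C)CCC/C(C)=C/C/C=C(\C)CCC(OC(=O)C(C)(C)C)c1ccoc1 | intermediate
17 | (2S,6E,9E)-13-(furan-3-yl)-2,6,10-trimethyl-1-oxotrideca-6,9-dien-13-yl pivalate | O=C[C@@H](C)CCC/C(C)=C/C/C=C(\C)CCC(OC(=O)C(C)(C)C)c1ccoc1 | intermediate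
18 | methyl 2-[bis(2,2,2-trifluoroethoxy)phosphoryl]acetate | COC(=O)CP(=O)(OCC(F)(F)F)OCC(F)(F)F | starting material
19 | methyl 2,2-dibromo-2-[bis(2,2,2-trifluoroethoxy)phosphoryl]acetate (not isolated) | COC(=O)C(Br)(Br)P(=O)(OCC(F)(F)F)OCC(F)(F)F | intermediate
20 | methyl 2-bromo-2-[bis(2,2,2-trifluoroethoxy)phosphoryl]acetate | COC(=O)C(Br)P(=O)(OCC(F)(F)F)OCC(F)(F)F | intermediate
21 | potassium salt of the carbanion of 20 (not isolated) | [K+].COC(=O)[C-](Br)P(=O)(OCC(F)(F)F)OCC(F)(F)F | intermediate
22 | methyl (2E,4S,8E,11E)-2-bromo-15-(furan-3-yl)-4,8,12-trimethyl-15-(pivaloyloxy)pentadeca-2,8,11-trienoate | COC(=O)/C(Br)=C\[C@@H](C)CCC/C(C)=C/C/C=C(\C)CCC(OC(=O)C(C)(C)C)c1ccoc1 | intermediate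
23 | (2E,4S,8E,11E)-2-bromo-15-(furan-3-yl)-4,8,12-trimethylpentadeca-2,8,11-triene-1,15-diol | OC/C(Br)=C\[C@@H](C)CCC/C(C)=C/C/C=C(\C)CCC(O)c1ccoc1 | intermediate
24 | (2E,4S,8E,11E)-2-bromo-15-(furan-3-yl)-15-hydroxy-4,8,12-trimethylpentadeca-2,8,11-trienal | O=C/C(Br)=C\[C@@H](C)CCC/C(C)=C/C/C=C(\C)CCC(O)c1ccoc1 | intermediate
25 | propionic acid | CCC(=O)O | starting material
26 | dilithium dianion of propionic acid (not isolated) | [Li+].[Li+].CC=C([O-])[O-] | intermediate
27 | (4E,6S,10E,13E)-4-bromo-17-(furan-3-yl)-3,17-dihydroxy-2,6,10,14-tetramethylheptadeca-4,10,13-trienoic acid | OC(=O)C(C)C(O)/C(Br)=C\[C@@H](C)CCC/C(C)=C/C/C=C(\C)CCC(O)c1ccoc1 | intermediate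
28 | (5E)-5-[(2S,6E,9E)-13-(furan-3-yl)-13-hydroxy-2,6,10-trimethyltrideca-6,9-dien-1-ylidene]-4-hydroxy-3-methyldihydrofuran-2(3H)-one | CC1C(O)/C(=C\[C@@H](C)CCC/C(C)=C/C/C=C(\C)CCC(O)c2ccoc2)OC1=O | intermediate
29 | (5E)-5-[(2S,6E,9E)-13-(furan-3-yl)-2,6,10-trimethyl-13-oxotrideca-6,9-dien-1-ylidene]-4-hydroxy-3-methylfuran-2(5H)-one | CC1=C(O)/C(=C\[C@@H](C)CCC/C(C)=C/C/C=C(\C)CCC(=O)c2ccoc2)OC1=O | target

**Total step count:** 14 steps.
**Longest linear sequence:** 11 steps (steps 1, 2, 3, 6, 7, 9, 10, 11, 12, 13, 14).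

**Steps most likely to fail**

Step 13. Activation of the C5–Br bond of a trisubstituted, α-branched alkenyl bromide may be slow. Base-induced dehydration of the β-hydroxy lactone or erosion of the alkene geometry could then compete at 65 °C. The fallback makes the same bond at room temperature by an oxidative coupling of a boron, not a halogen, partner. It sets out from 27, which is converted with retention by Miyaura borylation (B2pin2, PdCl2(PPh3)2, PPh3, KOPh, toluene, 50 °C) into (4Z,6S,10E,13E)-17-(furan-3-yl)-3,17-dihydroxy-2,6,10,14-tetramethyl-4-(4,4,5,5-tetramethyl-1,3,2-dioxaborolan-2-yl)heptadeca-4,10,13-trienoic acid F1, with boron trans to C7. A Chan–Lam-type intramolecular O-alkenylation of the carboxylic acid (Cu(OAc)2, pyridine, 4 Å sieves, air, CH2Cl2, rt) should then close the ring with retention and come back to the route at 28.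

Step 12. The strongly basic dianion may deprotonate C7–H (γ to the aldehyde), which would erode the stereocentre. It may also isomerise the strained ester-cis bromoenal, or add in the conjugate sense, before carbonyl addition is complete. The fallback forms the C3–C4 bond under neutral conditions. It sets out from 24, which in a Reformatsky reaction with ethyl 2-bromopropanoate and activated Zn (THF, 0 °C) should give ethyl (4E,6S,10E,13E)-4-bromo-17-(furan-3-yl)-3,17-dihydroxy-2,6,10,14-tetramethylheptadeca-4,10,13-trienoate F5. Saponification (LiOH, THF/H2O, 0 °C) then comes back to the route at 27.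

Step 9. The kinetic preference for the ester-cis (2E) isomer may be insufficient with an α-branched aldehyde, so that the wrong alkene geometry would be carried into the ring closure. The fallback fixes the geometry by a stereospecific syn-addition to an alkyne. It sets out from 17:
- Seyferth–Gilbert homologation with dimethyl (1-diazo-2-oxopropyl)phosphonate (K2CO3, MeOH, 0 °C) should give (3S,7E,10E)-14-(furan-3-yl)-3,7,11-trimethyltetradeca-7,10-dien-1-yn-14-yl pivalate F2.
- Deprotonation (LiN(i-Pr)2, THF, -78 °C) and trapping with methyl chloroformate gives methyl (4S,8E,11E)-15-(furan-3-yl)-4,8,12-trimethyl-15-(pivaloyloxy)pentadeca-8,11-dien-2-ynoate F3.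
- Palladium-catalysed hydrostannation (Bu3SnH, Pd(PPh3)4, THF, 0 °C) adds H and Sn syn with tin α to the ester, to give methyl (2E,4S,8E,11E)-15-(furan-3-yl)-4,8,12-trimethyl-15-(pivaloyloxy)-2-(tributylstannyl)pentadeca-2,8,11-trienoate F4, in which the ester is cis to C7.
- Bromodestannylation with retention (NBS, CH2Cl2, -40 °C, dark) comes back to the route at 22.

**Further compounds**

F1 | step 13 | (4Z,6S,10E,13E)-17-(furan-3-yl)-3,17-dihydroxy-2,6,10,14-tetramethyl-4-(4,4,5,5-tetramethyl-1,3,2-dioxaborolan-2-yl)heptadeca-4,10,13-trienoic acid | OC(=O)C(C)C(O)/C(B1OC(C)(C)C(C)(C)O1)=C\[C@@H](C)CCC/C(C)=C/C/C=C(\C)CCC(O)c1ccoc1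
F2 | step 9 | (3S,7E,10E)-14-(furan-3-yl)-3,7,11-trimethyltetradeca-7,10-dien-1-yn-14-yl pivalate | C#C[C@@H](C)CCC/C(C)=C/C/C=C(\C)CCC(OC(=O)C(C)(C)C)c1ccoc1
F3 | step 9 | methyl (4S,8E,11E)-15-(furan-3-yl)-4,8,12-trimethyl-15-(pivaloyloxy)pentadeca-8,11-dien-2-ynoate | COC(=O)C#C[C@@H](C)CCC/C(C)=C/C/C=C(\C)CCC(OC(=O)C(C)(C)C)c1ccoc1
F4 | step 9 | methyl (2E,4S,8E,11E)-15-(furan-3-yl)-4,8,12-trimethyl-15-(pivaloyloxy)-2-(tributylstannyl)pentadeca-2,8,11-trienoate | COC(=O)/C(=C\[C@@H](C)CCC/C(C)=C/C/C=C(\C)CCC(OC(=O)C(C)(C)C)c1ccoc1)[Sn](CCCC)(CCCC)CCCC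
F5 | step 12 | ethyl (4E,6S,10E,13E)-4-bromo-17-(furan-3-yl)-3,17-dihydroxy-2,6,10,14-tetramethylheptadeca-4,10,13-trienoate | CCOC(=O)C(C)C(O)/C(Br)=C\[C@@H](C)CCC/C(C)=C/C/C=C(\C)CCC(O)c1ccoc1
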